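A direct plan would buy the stereocentre as D-tyrosine A1, convert it by nitrite deamination in methoxyacetic acid and double O-prenylation into the aryl prenyl ether ester A2, and move the aryl-bound prenyl group to the ortho carbon by a photochemical shift.
It would then close the lactone by Dieckmann condensation to the 3-methoxytetronic acid A3, form the enol triflate A4 and attach the 4-hydroxyphenyl ring by a nickel-catalysed reductive coupling with 4-iodophenol A5.
Weak point 1, the photochemical O-to-C prenyl shift: a radical-pair recombination that would give ortho product, cleavage to the phenol and other recombination products side by side, at high dilution and partial conversion.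
Weak point 2, the Dieckmann ring closure with excess amide base: the only stereocentre would then be an enolisable α-acyloxy ester C–H, so the purchased chirality (an unnatural amino acid) would be at risk in the step that builds the ring.
Weak point 3, the final aryl–alkenyl coupling: an untested cross-electrophile reaction on an enol triflate with two free phenols and a labile C5–H, placed last, where failure would cost the whole sequence.

**Retrosynthetic overview** (ring B = lactone O1, C2(=O), C3(OMe), C4, C5; ring A = 4-hydroxyphenyl on C4; C6 = benzylic CH2 to ring C, the prenylated phenol)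
The only stereocentre, C5, bears a hydrogen that is γ to C2=O and allylic to C3=C4, so it is created last: C5–H and C6–H come from enantioselective hydrogenation of the flat, achiral (Z)-C5=C6 dienolide 14 under neutral conditions.
C5=C6 is cut by a vinylogous aldol condensation between methoxyfuranone 6 and 4-hydroxy-3-prenylbenzaldehyde 9.
Ring B closes first, from 4-hydroxyphenylpyruvic acid 1 (C2, C3, C4 and ring A) and formaldehyde (C5) through C4–C5 and O1–C2; the C3 methoxy group comes from acid-catalysed enol etherification.
The design needs no chiral starting material and exposes the stereocentre to no base, needs no late aryl coupling (ring A is in the first starting material), and puts the prenyl group on ring C by ground-state C-alkylation before the fragments are joined.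

Key step: step 6

The sense of induction in step 6 cannot be taken from a closely matching case; a first run would show which BINAP enantiomer furnishes (R)-15, and that one would be used. TBS = tert-butyldimethylsilyl.

Step 1
Reactants: 1 3-(4-hydroxyphenyl)-2-oxopropanoic acid (4-hydroxyphenylpyruvic acid); 2 formaldehyde (37% in water)
Product: 4 3-hydroxy-4-(4-hydroxyphenyl)furan-2(5H)-one, via aldol adduct 3 (not isolated)
Conditions: 2 (1.05 equiv), K2CO3 (2.2 equiv), H2O, N2, 23 °C, 12 h; then 6 M HCl to pH 1, 60 °C, 1 h
Reagents that add atoms: none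
Why: Crossed aldol addition of the enolised arylpyruvate (C4 as nucleophile) to formaldehyde, which should outrun self-condensation because formaldehyde is by far the better electrophile, followed by acid lactonisation of 3 and enolisation toward ring A, closes ring B through C4–C5 and O1–C2; the stereocentre of 3 is lost on enolisation.

Step 2
Reactants: 4 3-hydroxy-4-(4-hydroxyphenyl)furan-2(5H)-one
Product: 6 4-(4-hydroxyphenyl)-3-methoxyfuran-2(5H)-one, via dimethyl ketal 5 (not isolated)
Conditions: HC(OMe)3 (3 equiv), TsOH·H2O (10 mol %), MeOH, 65 °C, 6 h; then toluene, 100 °C, MeOH distilled off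
Reagents that add atoms: methanol, CO; trimethyl orthoformate, COC(OC)OC
Why: Acid-catalysed enol etherification of a diosphenol-type α-keto lactone, in which C4-protonation, ketalisation of the electrophilic C3 carbonyl to 5 and loss of methanol toward C4 should give the aryl-conjugated enol ether, while a phenol is not alkylated by methanol and acid, which secures O-selectivity without a protecting group; no stereocentre.

Step 3
Reactants: 7 4-hydroxybenzaldehyde; 8 1-bromo-3-methylbut-2-ene (prenyl bromide)
Product: 9 4-hydroxy-3-(3-methylbut-2-en-1-yl)benzaldehyde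
Conditions: 8 (1.0 equiv), 10% aq KOH (1.0 equiv), 23 °C, 24 h; then dilute HCl; chromatography, unreacted 7 recovered
Reagents that add atoms: none
Why: ortho-C-alkylation of an ambident phenoxide in water, where hydrogen bonding shields the oxygen and SN2 attack from the ortho carbon (para is blocked by the formyl group) on the primary carbon of 8 should give the linear prenyl group after re-aromatisation; no stereocentre.

Step 4
Reactants: 6 4-(4-hydroxyphenyl)-3-methoxyfuran-2(5H)-one; 9 4-hydroxy-3-(3-methylbut-2-en-1-yl)benzaldehyde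
Product: 13 (Z)-5-[4-(TBS-oxy)-3-(3-methylbut-2-en-1-yl)benzylidene]-4-[4-(TBS-oxy)phenyl]-3-methoxyfuran-2(5H)-one, via silyloxyfuran 10 (not isolated), via silylated aldehyde 11 (not isolated), via silyl aldol adduct 12 (not isolated)
Conditions: 9 (1.1 equiv), TBSOTf (3.5 equiv), iPr2NEt (5 equiv), CH2Cl2, 0 to 23 °C, 2 h; then DBU (2.5 equiv), 23 °C, 6 h
Reagents that add atoms: tert-butyldimethylsilyl trifluoromethanesulfonate, CC(C)(C)[Si](C)(C)OS(=O)(=O)C(F)(F)F
Why: One-pot vinylogous Mukaiyama aldol addition and E1cB elimination, in which TBSOTf/iPr2NEt silylates both phenols and turns 6 into the 2-silyloxyfuran 10, which adds through C5 to the silyl-activated aldehyde 11 to give 12, and DBU then expels silanolate to give the thermodynamically preferred (Z)-alkene with ring C syn to O1 and away from ring A; no stereocentre remains.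

Step 5
Reactants: 13 (Z)-5-[4-(TBS-oxy)-3-(3-methylbut-2-en-1-yl)benzylidene]-4-[4-(TBS-oxy)phenyl]-3-methoxyfuran-2(5H)-one
Product: 14 (Z)-5-[4-hydroxy-3-(3-methylbut-2-en-1-yl)benzylidene]-4-(4-hydroxyphenyl)-3-methoxyfuran-2(5H)-one
Conditions: Bu4NF (2.2 equiv), AcOH (2.5 equiv), THF, 0 °C, 1 h
Reagents that add atoms: none
Why: Fluoride cleavage of the two aryl silyl ethers (driven by the strong Si–F bond), buffered with acetic acid so that the enol lactone is not opened, is done on the achiral dienolide so that no fluoride or base is needed once C5 is a stereocentre.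

Step 6
Reactants: 14 (Z)-5-[4-hydroxy-3-(3-methylbut-2-en-1-yl)benzylidene]-4-(4-hydroxyphenyl)-3-methoxyfuran-2(5H)-one
Product: 15 (R)-5-[4-hydroxy-3-(3-methylbut-2-en-1-yl)benzyl]-4-(4-hydroxyphenyl)-3-methoxyfuran-2(5H)-one (target)
Conditions: Ru(OAc)2(BINAP) (2 mol %, the appropriate enantiomer), H2 (60 bar), THF, 40 °C, 24 h
Reagents that add atoms: none
Why: Proposed new method: enantioselective hydrogenation of the exocyclic enol-lactone C5=C6 bond of a cross-conjugated (Z)-5-arylidene butenolide that also carries a prenyl group; the ruthenium monohydride formed from the diacetate complex and H2 should coordinate and insert the exocyclic alkene and be cleaved by H2, so that both hydrogens arrive on one face of the planar dienolide. The closest known reaction types are the BINAP–ruthenium hydrogenation of diketene and γ-methylene-γ-butyrolactone and the metal-catalysed hydrogenation of 3-ylidenephthalides to 3-substituted phthalides; that an isolated trisubstituted alkene survives BINAP–ruthenium hydrogenation is known from geraniol. No ring is closed in this step. The only stereocentre, C5, is set by the C2-symmetric diphosphine, which distinguishes the two faces of the single (Z)-isomer, with the ligand enantiomer chosen as stated above. The step needs chemoselectivity for C5=C6 over the prenyl alkene and the C3=C4 bond, which the substrate should secure because C5=C6 is the only oxygen-activated and accessible alkene, the prenyl group has no coordinating neighbour and C3=C4 is tetrasubstituted. The conditions are neutral, so the acidic C5–H of the product should not be epimerised.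

## Compound list
1 | 3-(4-hydroxyphenyl)-2-oxopropanoic acid | O=C(O)C(=O)Cc1ccc(O)cc1 | starting material
2 | formaldehyde | C=O | starting material
3 | 4-hydroxy-3-(4-hydroxyphenyl)-2-oxobutanoic acid (racemic) | O=C(O)C(=O)C(CO)c1ccc(O)cc1 | intermediate
4 | 3-hydroxy-4-(4-hydroxyphenyl)furan-2(5H)-one | O=C1OCC(c2ccc(O)cc2)=C1O | intermediate
5 | 4-(4-hydroxyphenyl)-3,3-dimethoxydihydrofuran-2(3H)-one (racemic) | COC1(OC)C(c2ccc(O)cc2)COC1=O | intermediate
6 | 4-(4-hydroxyphenyl)-3-methoxyfuran-2(5H)-one | COC1=C(c2ccc(O)cc2)COC1=O | intermediate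
7 | 4-hydroxybenzaldehyde | O=Cc1ccc(O)cc1 | starting material
8 | 1-bromo-3-methylbut-2-ene | CC(C)=CCBr | starting material
9 | 4-hydroxy-3-(3-methylbut-2-en-1-yl)benzaldehyde | CC(C)=CCc1cc(C=O)ccc1O | intermediate
10 | tert-butyl{[4-(4-{[tert-butyl(dimethyl)silyl]oxy}phenyl)-3-methoxyfuran-2-yl]oxy}dimethylsilane | COc1c(O[Si](C)(C)C(C)(C)C)occ1-c1ccc(O[Si](C)(C)C(C)(C)C)cc1 | intermediate
11 | 4-{[tert-butyl(dimethyl)silyl]oxy}-3-(3-methylbut-2-en-1-yl)benzaldehyde | CC(C)=CCc1cc(C=O)ccc1O[Si](C)(C)C(C)(C)C | intermediate
12 | 5-{(TBS-oxy)[4-(TBS-oxy)-3-(3-methylbut-2-en-1-yl)phenyl]methyl}-4-[4-(TBS-oxy)phenyl]-3-methoxyfuran-2(5H)-one (mixture of diastereomers) | COC1=C(c2ccc(O[Si](C)(C)C(C)(C)C)cc2)C(C(O[Si](C)(C)C(C)(C)C)c2ccc(O[Si](C)(C)C(C)(C)C)c(CC=C(C)C)c2)OC1=O | intermediate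
13 | (Z)-5-[4-(TBS-oxy)-3-(3-methylbut-2-en-1-yl)benzylidene]-4-[4-(TBS-oxy)phenyl]-3-methoxyfuran-2(5H)-one | COC1=C(c2ccc(O[Si](C)(C)C(C)(C)C)cc2)/C(=C/c2ccc(O[Si](C)(C)C(C)(C)C)c(CC=C(C)C)c2)OC1=O | intermediate
14 | (Z)-5-[4-hydroxy-3-(3-methylbut-2-en-1-yl)benzylidene]-4-(4-hydroxyphenyl)-3-methoxyfuran-2(5H)-one | COC1=C(c2ccc(O)cc2)/C(=C/c2ccc(O)c(CC=C(C)C)c2)OC1=O | intermediate
15 | (R)-5-[4-hydroxy-3-(3-methylbut-2-en-1-yl)benzyl]-4-(4-hydroxyphenyl)-3-methoxyfuran-2(5H)-one | COC1=C(c2ccc(O)cc2)[C@@H](Cc2ccc(O)c(CC=C(C)C)c2)OC1=O | target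

Total step count: 6. Longest linear sequence: 5 (steps 1, 2, 4, 5, 6).

**Steps most likely to fail**

1. Step 6 (proposed new method). The catalyst may discriminate the two faces of the dienolide poorly, or hydrogen may also be delivered to the prenyl alkene or the exocyclic bond may migrate. The fallback uses known chemistry and sets out from 13. Copper hydride conjugate reduction with [(Ph3P)CuH]6 in toluene with tert-butanol should add hydride to the unhindered C6 terminus and leave the prenyl group alone, giving racemic 5-[4-(TBS-oxy)-3-(3-methylbut-2-en-1-yl)benzyl]-4-[4-(TBS-oxy)phenyl]-3-methoxyfuran-2(5H)-one F1. Preparative chromatography on a chiral stationary phase would separate the (R)-bis-silyl lactone F2 from the (S)-bis-silyl lactone F3. F3 would be racemised through its furanolate with DBU in dry THF and returned to the separation. F2 would be desilylated with Bu4NF/AcOH at 0 °C, which comes back to the route at 15.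

2. Step 2. Loss of methanol from ketal 5 may stall, or the lactone may be opened by methanol under acid. The fallback sets out from 4 and changes to a protect-then-alkylate approach. TBSCl/imidazole in DMF would give 3-(TBS-oxy)-4-[4-(TBS-oxy)phenyl]furan-2(5H)-one F4. Dilute acetic acid in THF/water should cleave only the acid-labile silyl enol ether to give 3-hydroxy-4-[4-(TBS-oxy)phenyl]furan-2(5H)-one F5. MeI/K2CO3 in acetone would then give 3-methoxy-4-[4-(TBS-oxy)phenyl]furan-2(5H)-one F6. F6 would enter the conditions of step 4 in place of 6 (one equivalent less TBSOTf), pass through the same silyloxyfuran 10 and come back to the route at 13.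

3. Step 3. O-Alkylation and double C-alkylation may consume the phenoxide, leaving little of the mono-C-prenyl product. The fallback sets out from 7 and replaces direct C-alkylation by a sigmatropic shift and a metathesis. Allyl bromide/K2CO3 in acetone would give 4-(allyloxy)benzaldehyde F7. Aromatic Claisen rearrangement in N,N-diethylaniline at 200 °C would give 3-allyl-4-hydroxybenzaldehyde F8. Cross-metathesis with excess 2-methylbut-2-ene and the second-generation Grubbs catalyst in CH2Cl2 would convert the allyl group into the prenyl group and come back to the route at 9.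

## Further compounds
F1 | step 6 | racemic 5-[4-(TBS-oxy)-3-(3-methylbut-2-en-1-yl)benzyl]-4-[4-(TBS-oxy)phenyl]-3-methoxyfuran-2(5H)-one | COC1=C(c2ccc(O[Si](C)(C)C(C)(C)C)cc2)C(Cc2ccc(O[Si](C)(C)C(C)(C)C)c(CC=C(C)C)c2)OC1=O
F2 | step 6 | (R)-5-[4-(TBS-oxy)-3-(3-methylbut-2-en-1-yl)benzyl]-4-[4-(TBS-oxy)phenyl]-3-methoxyfuran-2(5H)-one | COC1=C(c2ccc(O[Si](C)(C)C(C)(C)C)cc2)[C@@H](Cc2ccc(O[Si](C)(C)C(C)(C)C)c(CC=C(C)C)c2)OC1=O
F3 | step 6 | (S)-5-[4-(TBS-oxy)-3-(3-methylbut-2-en-1-yl)benzyl]-4-[4-(TBS-oxy)phenyl]-3-methoxyfuran-2(5H)-one | COC1=C(c2ccc(O[Si](C)(C)C(C)(C)C)cc2)[C@H](Cc2ccc(O[Si](C)(C)C(C)(C)C)c(CC=C(C)C)c2)OC1=O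
F4 | step 2 | 3-(TBS-oxy)-4-[4-(TBS-oxy)phenyl]furan-2(5H)-one | CC(C)(C)[Si](C)(C)OC1=C(c2ccc(O[Si](C)(C)C(C)(C)C)cc2)COC1=O
F5 | step 2 | 3-hydroxy-4-[4-(TBS-oxy)phenyl]furan-2(5H)-one | OC1=C(c2ccc(O[Si](C)(C)C(C)(C)C)cc2)COC1=O
F6 | step 2 | 3-methoxy-4-[4-(TBS-oxy)phenyl]furan-2(5H)-one | COC1=C(c2ccc(O[Si](C)(C)C(C)(C)C)cc2)COC1=O
F7 | step 3 | 4-(allyloxy)benzaldehyde | C=CCOc1ccc(C=O)cc1
F8 | step 3 | 3-allyl-4-hydroxybenzaldehyde | C=CCc1cc(C=O)ccc1O
A1 | direct plan | D-tyrosine | N[C@H](Cc1ccc(O)cc1)C(=O)O
A2 | direct plan | 3-methylbut-2-en-1-yl (R)-2-(2-methoxyacetoxy)-3-[4-(3-methylbut-2-en-1-yloxy)phenyl]propanoate | COCC(=O)O[C@H](Cc1ccc(OCC=C(C)C)cc1)C(=O)OCC=C(C)C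
A3 | direct plan | (R)-4-hydroxy-5-[4-hydroxy-3-(3-methylbut-2-en-1-yl)benzyl]-3-methoxyfuran-2(5H)-one | COC1=C(O)[C@@H](Cc2ccc(O)c(CC=C(C)C)c2)OC1=O
A4 | direct plan | (R)-2-[4-hydroxy-3-(3-methylbut-2-en-1-yl)benzyl]-4-methoxy-5-oxo-2,5-dihydrofuran-3-yl trifluoromethanesulfonate | COC1=C(OS(=O)(=O)C(F)(F)F)[C@@H](Cc2ccc(O)c(CC=C(C)C)c2)OC1=O
A5 | direct plan | 4-iodophenol | Oc1ccc(I)cc1
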